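**Retrosynthetic overview**

1. Prinsepiol is a C2-symmetric, cis-fused 3,7-dioxabicyclo[3.3.0]octane whose two ring-fusion carbons C1 and C5 are both tertiary carbinols. The C1(OH)–C5(OH) bond, shared by both tetrahydrofuran rings, is a pinacol retron.
2. Cutting it leaves the eight-membered periphery (C1–C2–O3–C4–C5–C6–O7–C8) as a (2R,6R)-2,6-diaryl-1,5-dioxocane-3,7-dione without any quaternary centre. Its two carbonyl carbons face each other 1,5 across the ring, so a transannular SmI2 pinacol coupling closes both five-membered rings and sets both carbinol centres from the two benzylic ones.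
3. The diketone comes from ozonolysis of the 3,7-dimethylene-1,5-dioxocane. That ring is built head-to-tail from two copies of one enantiopure (R)-2-methylene-1-aryl-1,3-diol unit by an intermolecular and then a ring-closing Williamson etherification.
4. The unit comes from O-TIPS-vanillin by an enantioselective Morita–Baylis–Hillman reaction and ester reduction. Ring order: eight-membered diether ring first, then both tetrahydrofuran rings together in the key step; desilylation ends the route.

Key step: step 11

Remark on the chemistry: the target SMILES is read as (1S,2R,5S,6R)-2,6-bis(4-hydroxy-3-methoxyphenyl)-3,7-dioxabicyclo[3.3.0]octane-1,5-diol, cis-fused, with both aryl groups on the convex face and cis to the neighbouring bridgehead hydroxyl. In names, Ar = 3-methoxy-4-(triisopropylsilyloxy)phenyl.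

**Route**

Step 1
Reactants: 1 vanillin (4-hydroxy-3-methoxybenzaldehyde)
Product: 2 3-methoxy-4-(triisopropylsilyloxy)benzaldehyde
Conditions: iPr3SiCl, imidazole, DMF, rt
Reagents that add atoms: triisopropylsilyl chloride, CC(C)[Si](Cl)(C(C)C)C(C)C
Why: Imidazole-mediated O-silylation of the phenol is a standard protection, and the bulky aryl TIPS ether should survive the hydride, alkoxide, ozone and SmI2 steps and fall to fluoride at the end.

Step 2
Reactants: 2 3-methoxy-4-(triisopropylsilyloxy)benzaldehyde; 3 1,1,1,3,3,3-hexafluoropropan-2-yl acrylate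
Product: 4 1,1,1,3,3,3-hexafluoropropan-2-yl (R)-2-[hydroxy(Ar)methyl]prop-2-enoate
Conditions: β-isocupreidine (0.1 equiv), DMF, −55 °C
Reagents that add atoms: none
Why: Enantioselective Morita–Baylis–Hillman reaction in which the quinuclidine nitrogen of the catalyst adds to the activated acrylate and its phenolic hydroxyl organises the aldol and elimination steps, a combination known to deliver the (R)-adduct from aromatic aldehydes, which sets the benzylic stereocentre that becomes C2 and C6 of the target.

Step 3
Reactants: 4 1,1,1,3,3,3-hexafluoropropan-2-yl (R)-2-[hydroxy(Ar)methyl]prop-2-enoate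
Product: 5 (R)-1-Ar-2-methylenepropane-1,3-diol
Conditions: iBu2AlH (3.5 equiv), CH2Cl2, −78 °C; aq. potassium sodium tartrate
Reagents that add atoms: none
Why: 1,2-Reduction of the activated acrylate ester by iBu2AlH should give the primary allylic alcohol without touching the aryl silyl ether or the stereocentre.

Step 4
Reactants: 5 (R)-1-Ar-2-methylenepropane-1,3-diol
Product: 7 (R)-2-(chloromethyl)-1-Ar-prop-2-en-1-ol, via primary mesylate 6 (not isolated)
Conditions: MsCl (1.05 equiv), 2,4,6-collidine, LiCl, DMF, −20 → 0 °C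
Reagents that add atoms: lithium chloride, [Li+].[Cl-]; methanesulfonyl chloride, CS(=O)(=O)Cl (its atoms remain only in intermediate 6)
Why: Selective sulfonylation of the unhindered primary allylic hydroxyl over the secondary benzylic one, followed by in situ chloride displacement of the allylic mesylate (SN2 and SN2' give the same product), should give the chloro alcohol with the stereocentre untouched.

Step 5
Reactants: 7 (R)-2-(chloromethyl)-1-Ar-prop-2-en-1-ol
Product: 8 (R)-{[2-(chloromethyl)-1-Ar-prop-2-en-1-yl]oxy}triethylsilane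
Conditions: Et3SiOTf, 2,6-lutidine, CH2Cl2, −78 °C
Reagents that add atoms: triethylsilyl trifluoromethanesulfonate, CC[Si](CC)(CC)OS(=O)(=O)C(F)(F)F
Why: Silylation with a silyl triflate and a non-nucleophilic base should mask the benzylic hydroxyl of the future electrophile without displacing the allylic chloride.

Step 6
Reactants: 8 (R)-{[2-(chloromethyl)-1-Ar-prop-2-en-1-yl]oxy}triethylsilane
Product: 9 (R)-triethyl{[2-(iodomethyl)-1-Ar-prop-2-en-1-yl]oxy}silane
Conditions: NaI, acetone, rt, dark
Reagents that add atoms: sodium iodide, [Na+].[I-]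
Why: Finkelstein exchange driven by precipitation of NaCl should turn the allylic chloride into the far more reactive allylic iodide, which differentiates the electrophile from the chloride-bearing nucleophile in step 7.

Step 7
Reactants: 7 (R)-2-(chloromethyl)-1-Ar-prop-2-en-1-ol (nucleophile); 9 (R)-triethyl{[2-(iodomethyl)-1-Ar-prop-2-en-1-yl]oxy}silane (electrophile, 1.2 equiv)
Product: 10 triethyl{[(R)-2-({[(R)-2-(chloromethyl)-1-Ar-prop-2-en-1-yl]oxy}methyl)-1-Ar-prop-2-en-1-yl]oxy}silane
Conditions: NaN(SiMe3)2 (1.0 equiv), THF, −78 °C; then 9, 15-crown-5, −78 → 0 °C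
Reagents that add atoms: none
Why: Williamson etherification in which the sodium alkoxide of 7 attacks the allylic iodide of 9 much faster than any allylic chloride, so self-condensation of 7 should be suppressed, and both benzylic centres are retained because only O–CH2 bonds form (SN2 and SN2' attack on the 2-substituted allyl unit give the same ether).

Step 8
Reactants: 10 triethyl{[(R)-2-({[(R)-2-(chloromethyl)-1-Ar-prop-2-en-1-yl]oxy}methyl)-1-Ar-prop-2-en-1-yl]oxy}silane
Product: 11 (R)-2-({[(R)-2-(chloromethyl)-1-Ar-prop-2-en-1-yl]oxy}methyl)-1-Ar-prop-2-en-1-ol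
Conditions: HF·pyridine, pyridine, THF, 0 °C
Reagents that add atoms: none
Why: Buffered HF·pyridine should cleave the secondary alkyl triethylsilyl ether much faster than the hindered aryl TIPS ethers (selective desilylation) and leave the allylic chloride and the benzylic ether intact.

Step 9
Reactants: 11 (R)-2-({[(R)-2-(chloromethyl)-1-Ar-prop-2-en-1-yl]oxy}methyl)-1-Ar-prop-2-en-1-ol
Product: 12 (2R,6R)-2,6-bis(Ar)-3,7-dimethylene-1,5-dioxocane
Conditions: NaH, 15-crown-5, THF, 45 °C, slow addition of 11 (final 2 mM)
Reagents that add atoms: none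
Why: Ring-closing Williamson etherification under pseudo-high dilution, helped by the two sp2 ring carbons and two ring oxygens that lower transannular strain (the parent 3,7-dimethylene-1,5-dioxocane is made the same way), should close the eight-membered ring, with SN2 and SN2' attack again converging on one product.

Step 10
Reactants: 12 (2R,6R)-2,6-bis(Ar)-3,7-dimethylene-1,5-dioxocane
Product: 14 (2R,6R)-2,6-bis(Ar)-1,5-dioxocane-3,7-dione, via bis-ozonide 13 (not isolated)
Conditions: O3, CH2Cl2, −78 °C (Sudan Red 7B end point); then PPh3, −78 °C → rt; used at once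
Reagents that add atoms: ozone, [O-][O+]=O
Why: Ozonolysis of the two electron-rich 1,1-disubstituted alkenes should outpace attack on the silylated guaiacyl rings at −78 °C with an indicator end point, and neutral PPh3 reduction of the ozonide avoids epimerizing the alpha-aryl ketones.

Step 11
Reactants: 14 (2R,6R)-2,6-bis(Ar)-1,5-dioxocane-3,7-dione
Product: 15 (1S,2R,5S,6R)-2,6-bis(Ar)-3,7-dioxabicyclo[3.3.0]octane-1,5-diol
Conditions: SmI2 (2.5 equiv), THF, −78 → −30 °C, no proton donor, no HMPA; aq. NH4Cl
Reagents that add atoms: none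
Why: Electron transfer from divalent samarium to one carbonyl of 14 gives a samarium ketyl whose carbon (C3) adds across the ring to the samarium-coordinated carbonyl carbon C7 held 1,5 to it, and a second electron transfer gives the bridged samarium diolate that is protonated on work-up (transannular pinacol coupling). The closest known reaction types are the transannular pinacol coupling of cyclooctane-1,5-dione to cis-bicyclo[3.3.0]octane-1,5-diol and the SmI2 pinacol cyclization of sugar-derived 1,5-dicarbonyl compounds that carry alpha-alkoxy groups. The single new C3–C7 bond closes both tetrahydrofuran rings at once, each in a 5-exo-trig mode (ketyl carbon onto a carbonyl whose C=O bond lies outside the forming C–C–O–C–C ring). The two new carbinol centres (C1 and C5 of 15) should be cis to each other because only the cis-fused bicycle is accessible and both oxygen atoms stay bound to samarium on the convex face; they are set relative to the (2R,6R) benzylic centres because folding places each aryl group pseudo-equatorially on the convex face (exo, cis to the neighbouring hydroxyl) and not inside the fold, which translates (2R,6R) into (1S,5S). The step needs C–C coupling to be faster than beta-scission of the ring C–O bonds at the ketyl stage and than enolization of the alpha-aryl ketones; the enforced proximity of C3 and C7, the absence of a proton donor and of HMPA, the neutral medium and the low temperature are meant to secure this.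

Step 12
Reactants: 15 (1S,2R,5S,6R)-2,6-bis(Ar)-3,7-dioxabicyclo[3.3.0]octane-1,5-diol
Product: 16 prinsepiol, (1S,2R,5S,6R)-2,6-bis(4-hydroxy-3-methoxyphenyl)-3,7-dioxabicyclo[3.3.0]octane-1,5-diol
Conditions: Bu4NF, AcOH, THF, 0 °C
Reagents that add atoms: none
Why: Acetic-acid-buffered fluoride desilylation should free both phenols without acid (which could ionize the electron-rich benzylic ethers) and without hydrogenolysis, so no stereocentre is touched.

**Compound list**

1 | vanillin | COc1cc(C=O)ccc1O | starting material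
2 | 3-methoxy-4-(triisopropylsilyloxy)benzaldehyde | COc1cc(C=O)ccc1O[Si](C(C)C)(C(C)C)C(C)C | intermediate
3 | 1,1,1,3,3,3-hexafluoropropan-2-yl acrylate | C=CC(=O)OC(C(F)(F)F)C(F)(F)F | starting material
4 | 1,1,1,3,3,3-hexafluoropropan-2-yl (R)-2-[hydroxy(Ar)methyl]prop-2-enoate | C=C(C(=O)OC(C(F)(F)F)C(F)(F)F)[C@H](O)c1ccc(O[Si](C(C)C)(C(C)C)C(C)C)c(OC)c1 | intermediate
5 | (R)-1-Ar-2-methylenepropane-1,3-diol | C=C(CO)[C@H](O)c1ccc(O[Si](C(C)C)(C(C)C)C(C)C)c(OC)c1 | intermediate
6 | (R)-2-[hydroxy(Ar)methyl]prop-2-en-1-yl methanesulfonate (primary mesylate) | C=C(COS(C)(=O)=O)[C@H](O)c1ccc(O[Si](C(C)C)(C(C)C)C(C)C)c(OC)c1 | intermediate (not isolated)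
7 | (R)-2-(chloromethyl)-1-Ar-prop-2-en-1-ol | C=C(CCl)[C@H](O)c1ccc(O[Si](C(C)C)(C(C)C)C(C)C)c(OC)c1 | intermediate
8 | (R)-{[2-(chloromethyl)-1-Ar-prop-2-en-1-yl]oxy}triethylsilane | C=C(CCl)[C@H](O[Si](CC)(CC)CC)c1ccc(O[Si](C(C)C)(C(C)C)C(C)C)c(OC)c1 | intermediate
9 | (R)-triethyl{[2-(iodomethyl)-1-Ar-prop-2-en-1-yl]oxy}silane | C=C(CI)[C@H](O[Si](CC)(CC)CC)c1ccc(O[Si](C(C)C)(C(C)C)C(C)C)c(OC)c1 | intermediate
10 | triethyl{[(R)-2-({[(R)-2-(chloromethyl)-1-Ar-prop-2-en-1-yl]oxy}methyl)-1-Ar-prop-2-en-1-yl]oxy}silane | C=C(CCl)[C@H](OCC(=C)[C@H](O[Si](CC)(CC)CC)c1ccc(O[Si](C(C)C)(C(C)C)C(C)C)c(OC)c1)c1ccc(O[Si](C(C)C)(C(C)C)C(C)C)c(OC)c1 | intermediate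
11 | (R)-2-({[(R)-2-(chloromethyl)-1-Ar-prop-2-en-1-yl]oxy}methyl)-1-Ar-prop-2-en-1-ol | C=C(CCl)[C@H](OCC(=C)[C@H](O)c1ccc(O[Si](C(C)C)(C(C)C)C(C)C)c(OC)c1)c1ccc(O[Si](C(C)C)(C(C)C)C(C)C)c(OC)c1 | intermediate
12 | (2R,6R)-2,6-bis(Ar)-3,7-dimethylene-1,5-dioxocane | C=C1CO[C@H](c2ccc(O[Si](C(C)C)(C(C)C)C(C)C)c(OC)c2)C(=C)CO[C@@H]1c1ccc(O[Si](C(C)C)(C(C)C)C(C)C)c(OC)c1 | intermediate
13 | bis-ozonide of 12 (1,2,4-trioxolanes spiro-fused at C3 and C7 of the dioxocane, mixture at the spiro centres) | C1OOC2(O1)CO[C@H](c3ccc(O[Si](C(C)C)(C(C)C)C(C)C)c(OC)c3)C1(OCOO1)CO[C@@H]2c1ccc(O[Si](C(C)C)(C(C)C)C(C)C)c(OC)c1 | intermediate (not isolated)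
14 | (2R,6R)-2,6-bis(Ar)-1,5-dioxocane-3,7-dione | O=C1CO[C@H](c2ccc(O[Si](C(C)C)(C(C)C)C(C)C)c(OC)c2)C(=O)CO[C@@H]1c1ccc(O[Si](C(C)C)(C(C)C)C(C)C)c(OC)c1 | intermediate
15 | (1S,2R,5S,6R)-2,6-bis(Ar)-3,7-dioxabicyclo[3.3.0]octane-1,5-diol (bis-TIPS-prinsepiol) | COc1cc([C@H]2OC[C@]3(O)[C@@H](c4ccc(O[Si](C(C)C)(C(C)C)C(C)C)c(OC)c4)OC[C@]23O)ccc1O[Si](C(C)C)(C(C)C)C(C)C | intermediate
16 | prinsepiol | COc1cc([C@H]2OC[C@]3(O)[C@@H](c4ccc(O)c(OC)c4)OC[C@]23O)ccc1O | target

**Step count and risks**

Total step count: 12. Longest linear sequence: 12 steps (1 → 16; step 7 joins two portions drawn from the same intermediate 7).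

The three steps most likely to fail:

1. Step 11 (transannular pinacol coupling). What may go wrong: reductive beta-scission of a ring C–O bond at the ketyl stage, enolization of the alpha-aryl ketone with loss of benzylic configuration, or folding of the ring with the aryl groups inside the fold (poor facial selectivity). Fallback: the C–C bond would be made on an open-chain diketone by a 5-exo ketyl–ketone pinacol cyclization and the second ring closed afterwards by etherification. It sets out from diol 5 (with iodide 9) and comes back at 15.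
   - Selective silylation of the primary hydroxyl of 5 (TBSCl, imidazole, CH2Cl2, −20 °C) would give the primary tert-butyldimethylsilyl ether F1.
   - Alkylation of its sodium alkoxide with 9 under the conditions of step 7 would give the open-chain bis-allyl ether F2.
   - Ozonolysis as in step 10 would give the acyclic diketone F3.
   - SmI2 in THF at −78 °C would close one tetrahydrofuran ring to the cis-3,4-diol F4. The cis-diol is expected from the samarium-bridged transition state, and the hydroxyl next to the ring aryl group should be cis to it because the larger silyloxymethyl group goes trans.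
   - HF·pyridine would remove the TBS and TES groups to give the tetraol F5.
   - NaH and N-tosylimidazole in THF would sulfonylate the primary hydroxyl and close the second ring by 5-exo-tet attack of the benzylic alkoxide, giving 15. A spiro-epoxide formed from the neighbouring tertiary alkoxide would be opened at its CH2 end by the same alkoxide, so both paths converge.

2. Step 9 (eight-membered Williamson ring closure). What may go wrong: intermolecular etherification (chain growth to oligomers) outrunning closure of the medium ring. Fallback: the eight-membered diketone would be reached by oxidative cleavage of a bicyclic alkene, so that only five-membered rings are ever closed. It sets out from 11 and comes back at 14.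
   - Ring-closing metathesis of the two 1,1-disubstituted alkenes of 11 (second-generation Hoveyda–Grubbs catalyst, toluene, 80 °C) would give the 2,5-dihydrofuran with a tetrasubstituted ring alkene F6.
   - NaH in THF would close the second five-membered ring by 5-exo-tet Williamson etherification to the bicyclic tetrasubstituted alkene F7.
   - Ozonolysis of the ring-fusion C=C of F7 (O3, CH2Cl2, −78 °C; then PPh3) would open the bicycle to the eight-membered diketone 14.

3. Step 2 (enantioselective Morita–Baylis–Hillman reaction). What may go wrong: slow addition to the electron-rich aldehyde, with incomplete conversion and erosion of enantiomeric purity. Fallback: racemic synthesis followed by resolution through diastereomeric esters. It sets out from 2 and comes back at 5.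
   - The racemic Morita–Baylis–Hillman reaction of 2 with methyl acrylate (1,4-diazabicyclo[2.2.2]octane, MeOH, rt) would give the racemic methyl ester F8.
   - Esterification with (S)-O-methylmandelic acid (DCC, DMAP, CH2Cl2, 0 °C) and chromatographic separation of the two diastereomers would give the (R)-carbinol (S)-O-methylmandelate F9; its carbinol configuration would be assigned from the anisotropic shifts of the mandelate.
   - iBu2AlH (CH2Cl2, −78 °C) would reduce the methyl ester and cleave the mandelate in one operation to give diol 5.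

**Further compounds**

F1 | step 11 | (R)-3-(tert-butyldimethylsilyloxy)-2-methylene-1-Ar-propan-1-ol | C=C(CO[Si](C)(C)C(C)(C)C)[C@H](O)c1ccc(O[Si](C(C)C)(C(C)C)C(C)C)c(OC)c1
F2 | step 11 | open-chain bis-allyl ether: (R)-1-Ar-2-({[(R)-1-Ar-2-(tert-butyldimethylsilyloxymethyl)prop-2-en-1-yl]oxy}methyl)prop-2-en-1-yl triethylsilyl ether | C=C(CO[Si](C)(C)C(C)(C)C)[C@H](OCC(=C)[C@H](O[Si](CC)(CC)CC)c1ccc(O[Si](C(C)C)(C(C)C)C(C)C)c(OC)c1)c1ccc(O[Si](C(C)C)(C(C)C)C(C)C)c(OC)c1
F3 | step 11 | acyclic diketone: (R)-1-Ar-1-{[(R)-3-Ar-2-oxo-3-(triethylsilyloxy)propyl]oxy}-3-(tert-butyldimethylsilyloxy)propan-2-one | O=C(CO[Si](C)(C)C(C)(C)C)[C@H](OCC(=O)[C@H](O[Si](CC)(CC)CC)c1ccc(O[Si](C(C)C)(C(C)C)C(C)C)c(OC)c1)c1ccc(O[Si](C(C)C)(C(C)C)C(C)C)c(OC)c1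
F4 | step 11 | (2R,3S,4S)-2-Ar-3-(tert-butyldimethylsilyloxymethyl)-4-[(R)-Ar(triethylsilyloxy)methyl]tetrahydrofuran-3,4-diol | COc1cc([C@H]2OC[C@](O)([C@@H](c3ccc(O[Si](C(C)C)(C(C)C)C(C)C)c(OC)c3)O[Si](CC)(CC)CC)[C@@]2(CO[Si](C)(C)C(C)(C)C)O)ccc1O[Si](C(C)C)(C(C)C)C(C)C
F5 | step 11 | (2R,3S,4S)-2-Ar-3-(hydroxymethyl)-4-[(R)-Ar(hydroxy)methyl]tetrahydrofuran-3,4-diol | COc1cc([C@H]2OC[C@](O)([C@@H](c3ccc(O[Si](C(C)C)(C(C)C)C(C)C)c(OC)c3)O)[C@@]2(CO)O)ccc1O[Si](C(C)C)(C(C)C)C(C)C
F6 | step 9 | (R)-[(5R)-5-Ar-4-(chloromethyl)-2,5-dihydrofuran-3-yl](Ar)methanol | ClCC1=C([C@H](O)c2ccc(O[Si](C(C)C)(C(C)C)C(C)C)c(OC)c2)CO[C@@H]1c1ccc(O[Si](C(C)C)(C(C)C)C(C)C)c(OC)c1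
F7 | step 9 | (2R,6R)-2,6-bis(Ar)-3,7-dioxabicyclo[3.3.0]oct-1(5)-ene | C1(=C2CO[C@@H]1c3ccc(O[Si](C(C)C)(C(C)C)C(C)C)c(OC)c3)CO[C@@H]2c3ccc(O[Si](C(C)C)(C(C)C)C(C)C)c(OC)c3
F8 | step 2 | racemic methyl 2-[hydroxy(Ar)methyl]prop-2-enoate | C=C(C(=O)OC)C(O)c1ccc(O[Si](C(C)C)(C(C)C)C(C)C)c(OC)c1
F9 | step 2 | methyl 2-{(R)-Ar[(S)-2-methoxy-2-phenylacetoxy]methyl}prop-2-enoate | C=C(C(=O)OC)[C@H](OC(=O)[C@@H](OC)c1ccccc1)c1ccc(O[Si](C(C)C)(C(C)C)C(C)C)c(OC)c1
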